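**Retrosynthetic overview**

- The strategy rests on the benzenoid ring C3a–C4–C5–C6–C7–C7a, which carries bromine on the three adjacent carbons C4, C5 and C6 and hydrogen only at C7. C4–Br and C6–Br are traced back to C–SiMe3 (ipso exchange), and C5–Br to bromination para to N1 of an N-tosylindoline.
- The pyrrole substituents come last: C2–Br from NBS on the 3-sulfanylindole 17, C3–SMe from sulfenylation of 4,5,6-tribromoindole 16, and the indole from indoline 14 by acid detosylation and dehydrogenation.
- Key disconnection: bis-silyl indoline 12 is cut by a rhodium [2+2+2] into ynamide diyne 10 and trimethylsilylacetylene 11 (bonds C3a–C7a, C4–C5, C6–C7). The five-membered ring N1–C2–C3–C3a–C7a closes first in the metallacycle, and the benzene ring closes second in the same step.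
- Diyne 10 comes from sulfonamide 4 by N-ethynylation through dichloroenamide 7; 4 comes from alcohol 1 and p-toluenesulfonamide 3.

Key step: step 5

Remark: indole numbering (N1, C2, C3, C3a, C4 to C7, C7a) is used for all bicyclic compounds and for the precursor carbons that become these positions.

**Route**

Step 1
Reactants: 1 4-(trimethylsilyl)but-3-yn-1-ol
Product: 2 4-(trimethylsilyl)but-3-yn-1-yl 4-methylbenzenesulfonate
Conditions: TsCl, Et3N, DMAP (cat.), CH2Cl2, 0 °C to rt
Reagents that add atoms: p-toluenesulfonyl chloride, Cc1ccc(cc1)S(=O)(=O)Cl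
Why: O-sulfonylation of a primary alcohol under amine/DMAP catalysis should proceed cleanly, since the silyl-capped alkyne is inert here and the tosylate is the leaving group for step 2.

Step 2
Reactants: 2 4-(trimethylsilyl)but-3-yn-1-yl 4-methylbenzenesulfonate; 3 p-toluenesulfonamide
Product: 4 4-methyl-N-[4-(trimethylsilyl)but-3-yn-1-yl]benzenesulfonamide
Conditions: 3 (3 equiv), K2CO3, dry MeCN, 80 °C
Reagents that add atoms: none
Why: SN2 N-alkylation of the sulfonamide anion at a primary tosylate, in which the threefold excess of 3 should suppress double alkylation and dry carbonate in an aprotic solvent should leave the C–SiMe3 bond intact.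

Step 3
Reactants: 4 4-methyl-N-[4-(trimethylsilyl)but-3-yn-1-yl]benzenesulfonamide; 5 trichloroethylene
Product: 7 N-[(E)-1,2-dichloroethenyl]-4-methyl-N-[4-(trimethylsilyl)but-3-yn-1-yl]benzenesulfonamide, via dichloroacetylene 6 (not isolated)
Conditions: 5 (1.2 equiv), Cs2CO3 (1.5 equiv), dry DMF, rt to 50 °C
Reagents that add atoms: none
Why: Carbonate removes HCl from 5 to give dichloroacetylene 6, which the sulfonamide anion traps at once by trans addition of N–H across the triple bond, the established route from secondary sulfonamides to (E)-1,2-dichloroenamides; anhydrous conditions are kept so that the alkynylsilane is not cleaved.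

Step 4
Reactants: 7 N-[(E)-1,2-dichloroethenyl]-4-methyl-N-[4-(trimethylsilyl)but-3-yn-1-yl]benzenesulfonamide
Product: 10 N-ethynyl-4-methyl-N-[4-(trimethylsilyl)but-3-yn-1-yl]benzenesulfonamide, via chloroynamide 8 (not isolated), via lithium ynamide 9 (not isolated)
Conditions: PhLi (2.3 equiv), THF, −78 to −40 °C; then H2O, −78 °C
Reagents that add atoms: none
Why: Dehydrochlorination of the dichloroenamide by PhLi gives chloroynamide 8, a second equivalent exchanges chlorine for lithium to give lithium ynamide 9, and protonation should deliver the terminal ynamide (known elimination and halogen–lithium exchange route to ynamides), while the silylalkyne and the sulfonyl group are inert to PhLi at −78 °C.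

Step 5
Reactants: 10 N-ethynyl-4-methyl-N-[4-(trimethylsilyl)but-3-yn-1-yl]benzenesulfonamide; 11 trimethylsilylacetylene
Product: 12 1-tosyl-4,6-bis(trimethylsilyl)indoline
Conditions: RhCl(PPh3)3 (5 mol%), 11 (5 equiv), degassed toluene, slow addition of 10 at rt, then 40–60 °C
Reagents that add atoms: none
Why: RhCl(PPh3)3 loses PPh3 and monovalent rhodium binds both alkynes of 10; oxidative coupling gives a rhodacyclopentadiene of trivalent rhodium in which C3a–C7a already exists, so the five-membered ring N1–C2–C3–C3a–C7a is closed by metallacycle formation across the three-atom tether. Alkyne 11 then inserts into the less hindered Rh–C7 bond and reductive elimination forms the remaining bond, so that C4–C5 and C6–C7 close the six-membered ring directly as an arene and monovalent rhodium is returned. The closest known reaction type is the RhCl(PPh3)3-catalysed crossed [2+2+2] cyclotrimerisation of N-sulfonyl ynamide 1,6-diynes with terminal alkynes to indolines. No stereocenter is formed. Cross-reaction against self-trimerisation of 10 is secured by slow addition of 10 to an excess of 11, which itself trimerises only slowly. The step needs the orientation that puts the SiMe3 of 11 on C6; this catalyst has no built-in preference for it and can place small substituents at C5, so the orientation rests on the substrate, in which a C5 silyl group would be wedged against the C4 SiMe3 group that is itself buttressed by the C3 methylene.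

Step 6
Reactants: 12 1-tosyl-4,6-bis(trimethylsilyl)indoline
Product: 13 4,6-dibromo-1-tosylindoline
Conditions: Br2 (2.3 equiv), pyridine (1 equiv), CH2Cl2, 0 °C to rt, dark
Reagents that add atoms: bromine, BrBr
Why: Ipso-bromodesilylation (electrophilic substitution at the silicon-bearing carbon, whose arenium ion is stabilised by the β-silicon effect) should replace both SiMe3 groups, which sit ortho and para to the alkyl-bearing C3a, faster than any C–H is attacked, while pyridine binds stray HBr so that protodesilylation cannot compete.

Step 7
Reactants: 13 4,6-dibromo-1-tosylindoline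
Product: 14 4,5,6-tribromo-1-tosylindoline
Conditions: Br2 (1.5 equiv), AcOH, 60 °C (FeBr3, 5 mol%, if the ring is too deactivated)
Reagents that add atoms: bromine, BrBr
Why: Electrophilic aromatic bromination directed para to the sulfonamide nitrogen should go to C5, because the only other free position, C7, is ortho to N1 and shielded by the tosyl group, as in the known C5-selective bromination of N-acyl and N-sulfonyl indolines.

Step 8
Reactants: 14 4,5,6-tribromo-1-tosylindoline
Product: 15 4,5,6-tribromoindoline
Conditions: conc. H2SO4, 0 °C to rt; then ice, aq. NaOH to pH 9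
Reagents that add atoms: none
Why: Acidolysis of an N-aryl sulfonamide (N-protonation, S–N cleavage, sulfonyl transfer to water) should free the nitrogen, the electron-poor ring disfavouring sulfonyl migration onto carbon and the aryl bromides being inert to acid; this is chosen over alkoxide-induced sulfinate elimination, which would risk aryne formation across C6–C7.

Step 9
Reactants: 15 4,5,6-tribromoindoline
Product: 16 4,5,6-tribromo-1H-indole
Conditions: DDQ (1.1 equiv), 1,4-dioxane, rt
Reagents that add atoms: none
Why: Dehydrogenation of a free indoline by DDQ (hydride abstraction at C2, then proton loss from C3) is driven by aromatisation of the pyrrole ring and should tolerate the aryl bromides.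

Step 10
Reactants: 16 4,5,6-tribromo-1H-indole
Product: 17 4,5,6-tribromo-3-(methylsulfanyl)-1H-indole
Conditions: MeSSMe, SO2Cl2, CH2Cl2, −20 to 0 °C; then 16, CH2Cl2, 0 °C
Reagents that add atoms: methanesulfenyl chloride, CSCl (made in the flask from dimethyl disulfide, CSSC)
Why: Electrophilic sulfenylation of the indole at C3, its most nucleophilic carbon, by a sulfenyl chloride should succeed despite the deactivating bromine atoms, since the electrophile is strong and no other position competes.

Step 11
Reactants: 17 4,5,6-tribromo-3-(methylsulfanyl)-1H-indole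
Product: 18 2,4,5,6-tetrabromo-3-methylsulfanyl-1H-indole
Conditions: NBS (1.0 equiv), dry CH2Cl2, 0 °C, dark
Reagents that add atoms: N-bromosuccinimide, O=C1CCC(=O)N1Br
Why: Electrophilic bromination of a 3-substituted indole with NBS goes to C2 (attack at C3 or sulfur, shift of bromine to C2, loss of a proton), and one equivalent under anhydrous conditions at 0 °C should avoid sulfoxide formation and attack at C7.

**Compound list**

1 | 4-(trimethylsilyl)but-3-yn-1-ol | C[Si](C)(C)C#CCCO | starting material
2 | 4-(trimethylsilyl)but-3-yn-1-yl 4-methylbenzenesulfonate | Cc1ccc(cc1)S(=O)(=O)OCCC#C[Si](C)(C)C | intermediate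
3 | p-toluenesulfonamide | Cc1ccc(cc1)S(N)(=O)=O | starting material
4 | 4-methyl-N-[4-(trimethylsilyl)but-3-yn-1-yl]benzenesulfonamide | Cc1ccc(cc1)S(=O)(=O)NCCC#C[Si](C)(C)C | intermediate
5 | trichloroethylene | ClC=C(Cl)Cl | starting material
6 | dichloroacetylene | ClC#CCl | intermediate (not isolated)
7 | N-[(E)-1,2-dichloroethenyl]-4-methyl-N-[4-(trimethylsilyl)but-3-yn-1-yl]benzenesulfonamide | Cl/C=C(/Cl)N(CCC#C[Si](C)(C)C)S(=O)(=O)c1ccc(C)cc1 | intermediate
8 | N-(chloroethynyl)-4-methyl-N-[4-(trimethylsilyl)but-3-yn-1-yl]benzenesulfonamide (chloroynamide) | ClC#CN(CCC#C[Si](C)(C)C)S(=O)(=O)c1ccc(C)cc1 | intermediate (not isolated)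
9 | lithium ynamide, N-(lithioethynyl)-4-methyl-N-[4-(trimethylsilyl)but-3-yn-1-yl]benzenesulfonamide | [Li]C#CN(CCC#C[Si](C)(C)C)S(=O)(=O)c1ccc(C)cc1 | intermediate (not isolated)
10 | N-ethynyl-4-methyl-N-[4-(trimethylsilyl)but-3-yn-1-yl]benzenesulfonamide | C#CN(CCC#C[Si](C)(C)C)S(=O)(=O)c1ccc(C)cc1 | intermediate
11 | trimethylsilylacetylene | C#C[Si](C)(C)C | starting material
12 | 1-tosyl-4,6-bis(trimethylsilyl)indoline | Cc1ccc(cc1)S(=O)(=O)N1CCc2c([Si](C)(C)C)cc([Si](C)(C)C)cc21 | intermediate
13 | 4,6-dibromo-1-tosylindoline | Cc1ccc(cc1)S(=O)(=O)N1CCc2c(Br)cc(Br)cc21 | intermediate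
14 | 4,5,6-tribromo-1-tosylindoline | Cc1ccc(cc1)S(=O)(=O)N1CCc2c(Br)c(Br)c(Br)cc21 | intermediate
15 | 4,5,6-tribromoindoline | Brc1cc2NCCc2c(Br)c1Br | intermediate
16 | 4,5,6-tribromo-1H-indole | Brc1cc2[nH]ccc2c(Br)c1Br | intermediate
17 | 4,5,6-tribromo-3-(methylsulfanyl)-1H-indole | CSc1c[nH]c2cc(Br)c(Br)c(Br)c12 | intermediate
18 | 2,4,5,6-tetrabromo-3-methylsulfanyl-1H-indole | CSc1c(Br)[nH]c2cc(Br)c(Br)c(Br)c12 | target

**Step count**

Total: 11 steps. Longest linear sequence: 11 steps (1 to 18); 3, 5 and 11 are bought.

**Steps most likely to fail**

Step 5. The monoalkyne may insert with the opposite orientation, so that its SiMe3 group ends at C5 next to the C4 silyl group; the silyl-capped alkyne of 10 may also enter the metallacycle too slowly, so that 10 consumes itself. The fallback removes the orientation question and sets out from 10. Cyclotrimerisation of 10 with acetylene gas (1 atm, RhCl(PPh3)3, toluene) should give 1-tosyl-4-(trimethylsilyl)indoline F1, the monoalkyne being symmetric. Sterically governed C–H borylation ([Ir(OMe)(cod)]2, 4,4'-di-tert-butyl-2,2'-bipyridine, B2pin2, THF, 80 °C) should then functionalise C6, the only ring C–H without an ortho substituent (C5 is next to SiMe3, C7 next to the sulfonylated nitrogen), giving 6-(4,4,5,5-tetramethyl-1,3,2-dioxaborolan-2-yl)-1-tosyl-4-(trimethylsilyl)indoline F2. CuBr2 in MeOH/H2O at 80 °C should convert C–B into C–Br to give 6-bromo-1-tosyl-4-(trimethylsilyl)indoline F3, and Br2/pyridine in CH2Cl2 should exchange the remaining C4 silyl group. The fallback comes back to the route at 13.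

Step 7. Attack at C7 (ortho to N1) may compete with attack at C5, which lies between two bromine atoms, or the deactivated ring may react incompletely. The fallback sets out from 13 and replaces electrophilic substitution by deprotonative metalation. TMPMgCl·LiCl in THF at −20 °C should remove the most acidic ring hydrogen, the one at C5 flanked by two bromine atoms, and the arylmagnesium species is quenched with 1,2-dibromo-1,1,2,2-tetrachloroethane. This gives 14 directly, where the fallback rejoins the route; no compound outside the list is made (F0).

Step 3. Carbonate in DMF may cleave the alkynyl C–SiMe3 bond, or dichloroacetylene may decompose faster than the sulfonamide adds to it. The fallback sets out from 4 and avoids both. N-formylation (NaH, then acetic formic anhydride, THF, 0 °C) should give N-formyl-4-methyl-N-[4-(trimethylsilyl)but-3-yn-1-yl]benzenesulfonamide F4. Dichloro-olefination of the formamide with PPh3/CCl4 in THF at 60 °C should give N-(2,2-dichloroethenyl)-4-methyl-N-[4-(trimethylsilyl)but-3-yn-1-yl]benzenesulfonamide F5. n-BuLi (2.2 equiv, THF, −78 °C) then induces elimination and chlorine–lithium exchange through 8 and 9, and protonation with water brings the fallback back to the route at 10.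

**Further compounds**

F1 | step 5 | 1-tosyl-4-(trimethylsilyl)indoline | Cc1ccc(cc1)S(=O)(=O)N1CCc2c([Si](C)(C)C)cccc21
F2 | step 5 | 6-(4,4,5,5-tetramethyl-1,3,2-dioxaborolan-2-yl)-1-tosyl-4-(trimethylsilyl)indoline | Cc1ccc(cc1)S(=O)(=O)N1CCc2c([Si](C)(C)C)cc(cc21)B1OC(C)(C)C(C)(C)O1
F3 | step 5 | 6-bromo-1-tosyl-4-(trimethylsilyl)indoline | Cc1ccc(cc1)S(=O)(=O)N1CCc2c([Si](C)(C)C)cc(Br)cc21
F0 | step 7 | none | none
F4 | step 3 | N-formyl-4-methyl-N-[4-(trimethylsilyl)but-3-yn-1-yl]benzenesulfonamide | O=CN(CCC#C[Si](C)(C)C)S(=O)(=O)c1ccc(C)cc1
F5 | step 3 | N-(2,2-dichloroethenyl)-4-methyl-N-[4-(trimethylsilyl)but-3-yn-1-yl]benzenesulfonamide | ClC(Cl)=CN(CCC#C[Si](C)(C)C)S(=O)(=O)c1ccc(C)cc1
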